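The data are calculated with constants of no real substance, noise included.

64.0% of the free monomer charged ended as monomer in chains in the summer run, and we start from that reading.

- summer: free monomer 1 M; transfer agent 0.060 M; initiator 10 mol%; impurity 34 mM; run made earlier
- flask: free monomer 2.0 M; transfer agent 0.0600 M; initiator 10 mol%; impurity 34 mM; time 12 min

summer run (percent of the free monomer charged)

| time / min | free monomer / % | monomer in chains / % |
|---|---|---|
| 1.33 | 16.0 | 54.5 |
| 3.00 | 2.7 | 64.0 |
| 6.00 | 0.2 | 64.4 |
| 10.0 | 0 | 63.6 |

(standard deviation of a reading: 1 percentage point)

- which holds at 12 min: what has brought the reaction to rest, or that it has not come to rest (it is still moving / forward and back rates have come level / all of the free monomer has reacted / no working catalyst is left)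
- conversion of free monomer at 12 min
- amount of monomer in chains at 12 min, in percent of the free monomer charged
- amount of monomer in chains if the flask were left three thousand times as long, in percent of the free monomer charged

- on the list of suspects stand: free monomer + initiator -> living end + monomer in chains; free monomer + living end -> monomer in chains + living end; living end + transfer agent -> dead chain; initiator + impurity -> spent initiator; free monomer -> uncatalysed product
- the reaction counts as stopped when no species that holds the free monomer changes by six tenths of a point or more over the second half of the time
- no earlier run changes the charge of initiator; that part of a forecast is a guess

Three suspects consume free monomer: initiator takes it up to form a living end, the living end adds it to chains, and free monomer turns into uncatalysed product unaided. The last two rates are each proportional to free monomer, so their ratio at one moment should follow the living ends. The summer ratio of chains to uncatalysed product, with the monomer taken up by initiator counted in the chains, is 1.78. It hardly drifted: 64.9% of the monomer reacted by 1.33 min was in chains.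

We turn the settings in turn. Time adds nothing by hand, since summer free monomer already read 0% at 10.0 min. Impurity keeps its charge, and we let it take initiator mole for mole. What remains, in charges of transfer agent, is the working initiator: 1.10 in summer. Doubling free monomer at the same loading raises this to 2.77 in the flask, more than the transfer agent can remove. No earlier run tests the initiator, so proportionality is our guess. The chain odds per working charge, our selectivity factor, are 1.62.

| Flask | Working initiator | Chain odds | Chain share |
|---|---|---|---|
| summer | 1.10 | 1.78 | 64.0% |
| flask | 2.77 | 4.47 | 81.7% |

The summer half-life of free monomer, 0.503 min, is far shorter than 12 min. We therefore expect the flask's free monomer to be consumed, with 81.7% in chains, now and later.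

The forecast says all of the free monomer has reacted: conversion 100%, 82% in chains at 12 min, and 82% if left. Its ground is “Catalyst therefore cannot run out”.

The flask gives all of the free monomer has reacted: conversion 100%, 83.6% in chains, and 83.6% if left.

    free monomer + initiator → living end + monomer in chains (k = 0.250 L mol⁻¹ s⁻¹)
    free monomer + living end → monomer in chains + living end, rate k2*[living end]*[free monomer] (k = 0.280 L mol⁻¹ s⁻¹)
    living end + transfer agent → dead chain (kL = 0.120 L mol⁻¹ s⁻¹)
    initiator + impurity → spent initiator (k = 25.0 L mol⁻¹ s⁻¹)
    free monomer → uncatalysed product (k = 0.00820 s⁻¹)

In the flask, half of the uncatalysed turnover is done by 0.237 min, sooner than the transfer agent's half-life of 0.63 min at 0.250 min. At 1.20 min, free monomer stands at 3.25% with 30.9% of the transfer agent left, and the final chain odds are 5.10 against our 4.47. For the neighbour with 0.50 M of free monomer, working initiator is 0.267, so 1.62 gives odds of 0.431 and a chain share of 30.1%; that flask holds 27.4%.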